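**Retrosynthetic overview** (numbering: C1 = lactone C=O, C7 = lactone carbinol, C8–C9–C10 = cyclopropane, C22 = CH3)
1. Target ⇐ 12E-olefin and C14–OH by directed epoxidation and fluoride-induced opening of a C12-silyl 13E-olefin ⇐ allylboration (C11–C12) of the C1–C11 lactone–cyclopropane aldehyde with an α-chiral γ-silyl allylboronate (C12–C22), itself from lithiation–borylation of (Z)-non-3-enyl carbamate.
2. Aldehyde ⇐ ring-closing metathesis (C4=C5) of the pent-4-enoate of a cyclopropyl homoallylic alcohol.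
3. Cyclopropane ⇐ 3-exo cation–olefin closure (C8–C10) of a trans-epoxide that carries a (Z)-enol carbamate ⇐ anti-chlorohydrin.
4. Key bond C8–C9: titanated allyl carbamate (homoenolate; C9 is the β-carbon of the latent C11 aldehyde, an acceptor used as a donor) adds to the acceptor carbonyl of (S)-2-chloropent-4-enal; this one C–Cl stereocentre relays to C7, C8 and C10.
5. Ring order: oxirane (transient) → cyclopropane → eight-membered lactone.

Assumption: the target is 4Z,7R,8R,10R,11R,12E,14S,16Z; the (2R,5R)-pyrrolidine catalyst of step 1 is taken to give the (S)-chloride (otherwise its antipode is used), and the silylvinylboronate of step 9 is taken as a catalogue item.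

**Route**

Step 1
Reactants: 1 pent-4-enal
Product: 2 (S)-2-chloropent-4-enal
Conditions: N-chlorosuccinimide (1.3 equiv), (2R,5R)-2,5-diphenylpyrrolidine (10 mol %), CH2Cl2, 0 °C to rt; pentane, filter, used as a cold solution
Reagents that add atoms: N-chlorosuccinimide, O=C1CCC(=O)N1Cl
Why: Enamine-catalysed asymmetric α-chlorination of a linear aldehyde, in which the C2-symmetric pyrrolidine shields one enamine face so that chlorine is delivered to give the (S)-chloride, the carbon that becomes C7 after one inversion.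

Step 2
Reactants: 3 allyl alcohol; 4 N,N-diisopropylcarbamoyl chloride
Product: 5 allyl N,N-diisopropylcarbamate
Conditions: NaH, THF, 0 °C; then 4, reflux
Reagents that add atoms: none
Why: O-carbamoylation of the sodium alkoxide by the carbamoyl chloride (standard Hoppe carbamate preparation), with no stereocentre involved.

Step 3
Reactants: 5 allyl N,N-diisopropylcarbamate; 2 (S)-2-chloropent-4-enal
Product: 8 (1Z,4R,5S)-5-chloro-4-hydroxyocta-1,7-dien-1-yl N,N-diisopropylcarbamate, via lithiated allyl carbamate 6 (not isolated), via allyltitanium triisopropoxide 7 (not isolated)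
Conditions: 5 (2.5 equiv), n-BuLi, TMEDA, Et2O, −78 °C; ClTi(OiPr)3, −78 °C; then 2 (1 equiv), −78 °C; aq NH4Cl
Reagents that add atoms: none
Why: Hoppe homoaldol reaction, in which the titanated allyl carbamate acts as a homoenolate (d3) equivalent and joins C9 to the aldehyde carbon C8 through a carbamate-chelated six-membered chair (γ-attack, Z-enol carbamate), while the Cornforth/polar Felkin–Anh preference of the α-chloro aldehyde, reinforced by kinetic selection of the matched enantiomer of the racemic titanium reagent used in excess, sets the anti-chlorohydrin (8R relative to 7S).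

Step 4
Reactants: 8 (1Z,4R,5S)-5-chloro-4-hydroxyocta-1,7-dien-1-yl N,N-diisopropylcarbamate
Product: 9 (Z)-3-[(2R,3R)-3-allyloxiran-2-yl]prop-1-en-1-yl N,N-diisopropylcarbamate
Conditions: KOH, EtOH, 0 °C to rt
Reagents that add atoms: none
Why: Intramolecular Williamson (3-exo-tet) closure of the anti-chlorohydrin alkoxide with inversion at C7 gives the trans-(7R,8R)-epoxide, the hindered enol carbamate being inert to hydroxide.

Step 5
Reactants: 9 (Z)-3-[(2R,3R)-3-allyloxiran-2-yl]prop-1-en-1-yl N,N-diisopropylcarbamate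
Product: 11 (1R,2R)-2-[(1R)-1-hydroxybut-3-en-1-yl]cyclopropane-1-carbaldehyde, via oxocarbenium zwitterion 10 (not isolated)
Conditions: BF3·OEt2 (1.1 equiv), CH2Cl2 (10 mM), −78 to −30 °C; aq NaHCO3
Reagents that add atoms: none
Why: Proposed new method: BF3 activation of the epoxide lets the electron-rich enol carbamate π bond, homoallylic to C8, attack C8 from the backside in a 3-exo cation–olefin closure (homoallyl to cyclopropylcarbinyl type; inversion at C8; the C11 unit anti to C7 gives the trans ring and so sets C10), after which the O-carbamoyl oxocarbenium loses its carbamoyl group to fluoride to unveil the aldehyde while the epoxide oxygen stays on C7 as the (R)-carbinol; the closest known reaction types are the Hoppe cycloalkylation of activated 4-hydroxy-1-alkenyl carbamates to cyclopropanecarbaldehydes, BF3-mediated additions of such enol carbamates to oxocarbenium ions, and cyclopropanations of homoallylic triflates by π-nucleophiles.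

Step 6
Reactants: 11 (1R,2R)-2-[(1R)-1-hydroxybut-3-en-1-yl]cyclopropane-1-carbaldehyde; 12 pent-4-enoic acid
Product: 13 (1R)-1-[(1R,2R)-2-formylcyclopropyl]but-3-en-1-yl pent-4-enoate
Conditions: N,N'-dicyclohexylcarbodiimide, DMAP (10 mol %), CH2Cl2, 0 °C to rt
Reagents that add atoms: none
Why: Steglich esterification of the secondary alcohol, to which the aldehyde is inert and in which no stereocentre is touched.

Step 7
Reactants: 13 (1R)-1-[(1R,2R)-2-formylcyclopropyl]but-3-en-1-yl pent-4-enoate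
Product: 14 (1R,2R)-2-[(2R,4Z)-8-oxo-3,6,7,8-tetrahydro-2H-oxocin-2-yl]cyclopropane-1-carbaldehyde
Conditions: second-generation Grubbs catalyst RuCl2(=CHPh)(PCy3)(1,3-dimesitylimidazolidin-2-ylidene) (5–10 mol %), CH2Cl2 (1 mM), 40 °C
Reagents that add atoms: none
Why: Ring-closing metathesis of the two terminal olefins at high dilution, where the eight-membered ring can hold only the Z-olefin and the branched C7 substituent favours the cyclisation-competent ester conformer.

Step 8
Reactants: 15 (Z)-non-3-en-1-ol; 4 N,N-diisopropylcarbamoyl chloride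
Product: 16 (Z)-non-3-en-1-yl N,N-diisopropylcarbamate
Conditions: NaH, THF, 0 °C; then 4, reflux
Reagents that add atoms: none
Why: Alkoxide O-carbamoylation as in step 2, installing the directing and leaving group for α-lithiation while leaving the 16Z olefin untouched.

Step 9
Reactants: 16 (Z)-non-3-en-1-yl N,N-diisopropylcarbamate; 17 (E)-2-(trimethylsilyl)vinylboronic acid pinacol ester
Product: 20 2-[(1E,3S,5Z)-1-(trimethylsilyl)undeca-1,5-dien-3-yl]-4,4,5,5-tetramethyl-1,3,2-dioxaborolane, via lithiated carbamate 18 (not isolated), via boronate complex 19 (not isolated)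
Conditions: s-BuLi, (+)-sparteine, Et2O, −78 °C, 5 h; 17, −78 °C; MgBr2·OEt2, −78 °C to reflux
Reagents that add atoms: none
Why: Hoppe–Aggarwal lithiation–borylation, in which sparteine-directed deprotonation gives the configurationally stable (R)-α-oxy carbanion at C14, boron is attached with retention, and the silylvinyl group then migrates from boron to carbon with inversion (MgBr2-promoted 1,2-metallate shift) to fix the (S)-C14–B stereocentre.

Step 10
Reactants: 20 2-[(1E,3S,5Z)-1-(trimethylsilyl)undeca-1,5-dien-3-yl]-4,4,5,5-tetramethyl-1,3,2-dioxaborolane; 14 (1R,2R)-2-[(2R,4Z)-8-oxo-3,6,7,8-tetrahydro-2H-oxocin-2-yl]cyclopropane-1-carbaldehyde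
Product: 23 (5Z,8R)-8-{(1R,2R)-2-[(1S,2R,3E,6Z)-1-hydroxy-2-(trimethylsilyl)dodeca-3,6-dien-1-yl]cyclopropyl}-3,4,7,8-tetrahydro-2H-oxocin-2-one, via butylboronate complex 21 (not isolated), via borinic ester 22 (not isolated)
Conditions: 20 (1.3 equiv), n-BuLi, THF, −78 °C; (CF3CO)2O, −78 °C; then 14 (1 equiv), −78 °C to rt; aq NaHCO3
Reagents that add atoms: none
Why: Allylboration through a closed chair by way of the in situ borinic ester, in which the α-substituent sits pseudo-equatorial (13E olefin) and the E-γ-silyl group gives the anti adduct, so that the C14–B chirality is transferred to C11 (the 11R arrangement of the target, labelled 11S here only because silicon changes the priorities) and to C12, the lactone never meeting a free organolithium.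

Step 11
Reactants: 23 (5Z,8R)-8-{(1R,2R)-2-[(1S,2R,3E,6Z)-1-hydroxy-2-(trimethylsilyl)dodeca-3,6-dien-1-yl]cyclopropyl}-3,4,7,8-tetrahydro-2H-oxocin-2-one
Product: 25 target, via epoxysilane 24 (not isolated)
Conditions: VO(acac)2 (5 mol %), t-BuOOH (1.05 equiv), CH2Cl2, 0 °C to rt; then n-Bu4NF, THF, 0 °C; pH 7 buffer
Reagents that add atoms: tert-butyl hydroperoxide, CC(C)(C)OO
Why: Hydroxyl-directed epoxidation touches only the C13=C14 olefin homoallylic to the C11–OH and delivers oxygen on the face anti to silicon (H-12 eclipsing the olefin), and fluoride-triggered anti β-elimination of the silyl epoxide (Peterson-type allylsilane to allylic alcohol transposition) then breaks C13–O to give the 12E olefin and the 14S carbinol.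

**Compound list**

1 | pent-4-enal | C=CCCC=O | starting material
2 | (S)-2-chloropent-4-enal | C=CC[C@H](Cl)C=O | intermediate
3 | allyl alcohol | C=CCO | starting material
4 | N,N-diisopropylcarbamoyl chloride | CC(C)N(C(C)C)C(Cl)=O | starting material
5 | allyl N,N-diisopropylcarbamate | C=CCOC(=O)N(C(C)C)C(C)C | intermediate
6 | 1-lithioallyl N,N-diisopropylcarbamate (TMEDA complex, racemic) | [Li]C(C=C)OC(=O)N(C(C)C)C(C)C | intermediate
7 | [1-(N,N-diisopropylcarbamoyloxy)allyl]titanium triisopropoxide (racemic) | C=CC(OC(=O)N(C(C)C)C(C)C)[Ti](OC(C)C)(OC(C)C)OC(C)C | intermediate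
8 | (1Z,4R,5S)-5-chloro-4-hydroxyocta-1,7-dien-1-yl N,N-diisopropylcarbamate (anti-chlorohydrin; 8R,7S in target numbering) | CC(C)N(C(C)C)C(=O)O/C=C\C[C@@H](O)[C@@H](Cl)CC=C | intermediate
9 | (Z)-3-[(2R,3R)-3-allyloxiran-2-yl]prop-1-en-1-yl N,N-diisopropylcarbamate (trans-epoxide) | CC(C)N(C(C)C)C(=O)O/C=C\C[C@H]1O[C@@H]1CC=C | intermediate
10 | zwitterion: trans-cyclopropane with O-carbamoyl oxocarbenium at C11 and BF3-bound (R)-alkoxide at C7 | CC(C)N(C(C)C)C(=O)[O+]=C[C@@H]1C[C@H]1[C@@H](CC=C)O[B-](F)(F)F | intermediate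
11 | (1R,2R)-2-[(1R)-1-hydroxybut-3-en-1-yl]cyclopropane-1-carbaldehyde | O=C[C@@H]1C[C@H]1[C@H](O)CC=C | intermediate
12 | pent-4-enoic acid | C=CCCC(=O)O | starting material
13 | (1R)-1-[(1R,2R)-2-formylcyclopropyl]but-3-en-1-yl pent-4-enoate | O=C[C@@H]1C[C@H]1[C@@H](CC=C)OC(=O)CCC=C | intermediate
14 | (1R,2R)-2-[(2R,4Z)-8-oxo-3,6,7,8-tetrahydro-2H-oxocin-2-yl]cyclopropane-1-carbaldehyde (C1–C11 aldehyde) | O=C[C@@H]1C[C@H]1[C@H]1C/C=C\CCC(=O)O1 | intermediate
15 | (Z)-non-3-en-1-ol | CCCCC/C=C\CCO | starting material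
16 | (Z)-non-3-en-1-yl N,N-diisopropylcarbamate | CCCCC/C=C\CCOC(=O)N(C(C)C)C(C)C | intermediate
17 | (E)-2-(trimethylsilyl)vinylboronic acid pinacol ester | C[Si](C)(C)/C=C/B1OC(C)(C)C(C)(C)O1 | starting material
18 | (R,Z)-1-lithionon-3-en-1-yl N,N-diisopropylcarbamate ((+)-sparteine complex) | CCCCC/C=C\C[C@@H]([Li])OC(=O)N(C(C)C)C(C)C | intermediate
19 | lithium boronate complex of 18 with 17 (C14 configuration retained) | [Li+].CCCCC/C=C\C[C@H](OC(=O)N(C(C)C)C(C)C)[B-]1(/C=C/[Si](C)(C)C)OC(C)(C)C(C)(C)O1 | intermediate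
20 | 2-[(1E,3S,5Z)-1-(trimethylsilyl)undeca-1,5-dien-3-yl]-4,4,5,5-tetramethyl-1,3,2-dioxaborolane | CCCCC/C=C\C[C@@H](/C=C/[Si](C)(C)C)B1OC(C)(C)C(C)(C)O1 | intermediate
21 | lithium B-butyl boronate complex of 20 | [Li+].CCCCC/C=C\C[C@@H](/C=C/[Si](C)(C)C)[B-]1(CCCC)OC(C)(C)C(C)(C)O1 | intermediate
22 | B-butyl borinic ester of 20 (pinacol oxygen trifluoroacetylated) | CCCCC/C=C\C[C@@H](/C=C/[Si](C)(C)C)B(CCCC)OC(C)(C)C(C)(C)OC(=O)C(F)(F)F | intermediate
23 | (5Z,8R)-8-{(1R,2R)-2-[(1S,2R,3E,6Z)-1-hydroxy-2-(trimethylsilyl)dodeca-3,6-dien-1-yl]cyclopropyl}-3,4,7,8-tetrahydro-2H-oxocin-2-one (anti-β-hydroxy allylsilane) | CCCCC/C=C\C/C=C/[C@@H]([Si](C)(C)C)[C@@H](O)[C@@H]1C[C@H]1[C@H]1C/C=C\CCC(=O)O1 | intermediate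
24 | 13,14-trans-epoxide of 23, oxygen anti to silicon (11S,12S,13R,14S by CIP) | CCCCC/C=C\C[C@@H]2O[C@H]2[C@@H]([Si](C)(C)C)[C@@H](O)[C@@H]1C[C@H]1[C@H]1C/C=C\CCC(=O)O1 | intermediate
25 | (5Z,8R)-8-{(1R,2R)-2-[(1R,2E,4S,6Z)-1,4-dihydroxydodeca-2,6-dien-1-yl]cyclopropyl}-3,4,7,8-tetrahydro-2H-oxocin-2-one | CCCCC/C=C\C[C@H](O)/C=C/[C@@H](O)[C@@H]1C[C@H]1[C@H]1C/C=C\CCC(=O)O1 | target

**Totals and risks**

Total step count: 11. Longest linear sequence: 8 steps (1 → 2 → 8 → 9 → 11 → 13 → 14 → 23 → 25).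

The three steps most likely to fail are steps 5, 7 and 10.

Step 5 (cationic cyclopropane closure; the epoxide may instead rearrange or be opened by the carbamate carbonyl). The fallback closes the ring anionically; it sets out from 2 and comes back at 11. The titanium ester homoenolate Cl3TiCH2CH2CO2iPr adds to 2 with the same Cornforth sense to give isopropyl (4R,5S)-5-chloro-4-hydroxyoct-7-enoate F1. K2CO3 in propan-2-ol closes this to isopropyl 3-[(2R,3R)-3-allyloxiran-2-yl]propanoate F2. LiN(SiMe3)2 in THF then drives the 3-exo-tet epoxy-enolate cycloalkylation (inversion at C8, trans ring) to isopropyl (1R,2R)-2-[(1R)-1-hydroxybut-3-en-1-yl]cyclopropane-1-carboxylate F3. Half-reduction with iBu2AlH at −78 °C returns 11.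

Step 7 (eight-membered ring-closing metathesis; oligomers may dominate). The fallback forms the Z-olefin first and closes the ring at the ester bond; it sets out from 11 and comes back at 14. Z-selective cross-metathesis of 11 with methyl pent-4-enoate, using the cyclometalated catalyst Ru(ONO2)(=CH-C6H4-2-OiPr)(C-bound 1-adamantyl-3-mesitylimidazolidin-2-ylidene), gives methyl (4Z,7R)-7-[(1R,2R)-2-formylcyclopropyl]-7-hydroxyhept-4-enoate F4. Me3SnOH hydrolysis gives (4Z,7R)-7-[(1R,2R)-2-formylcyclopropyl]-7-hydroxyhept-4-enoic acid F5. Yamaguchi lactonisation (2,4,6-trichlorobenzoyl chloride, Et3N, then DMAP, toluene, high dilution) gives 14, the Z-olefin pre-organising the seco acid.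

Step 10 (the E-selective, anti allylboration must hold for both C11 and, by relay, C14). The fallback runs through the opposite olefin geometry and a sigmatropic oxygen transfer instead; it sets out from 16 (with 14) and comes back at 25. Lithiation of 16 with s-BuLi/(−)-sparteine gives (S,Z)-1-lithionon-3-en-1-yl N,N-diisopropylcarbamate F6. Borylation with (E)-2-(phenylsulfanyl)vinyl-9-BBN and 1,2-shift at low temperature give 9-[(1E,3R,5Z)-1-(phenylsulfanyl)undeca-1,5-dien-3-yl]-9-borabicyclo[3.3.1]nonane F7. This is trapped in situ by 14 at −78 °C; a dialkylborane chair puts the α-substituent axial, which gives the 13Z olefin and the anti adduct (5Z,8R)-8-{(1R,2R)-2-[(1S,2R,3Z,6Z)-1-hydroxy-2-(phenylsulfanyl)dodeca-3,6-dien-1-yl]cyclopropyl}-3,4,7,8-tetrahydro-2H-oxocin-2-one F8. One equivalent of mCPBA at −78 °C oxidises only sulfur to the sulfoxide of that sulfide F9. Its [2,3]-sigmatropic (Mislow–Evans) shift delivers oxygen to C14 on the face syn to sulfur to give the 14-O-phenylsulfenate of the target, F10 (12E, 14S). Et2NH in MeOH cleaves this to 25.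

Further compounds
F1 | step 5 | isopropyl (4R,5S)-5-chloro-4-hydroxyoct-7-enoate | CC(C)OC(=O)CC[C@@H](O)[C@@H](Cl)CC=C
F2 | step 5 | isopropyl 3-[(2R,3R)-3-allyloxiran-2-yl]propanoate | CC(C)OC(=O)CC[C@H]1O[C@@H]1CC=C
F3 | step 5 | isopropyl (1R,2R)-2-[(1R)-1-hydroxybut-3-en-1-yl]cyclopropane-1-carboxylate | CC(C)OC(=O)[C@@H]1C[C@H]1[C@H](O)CC=C
F4 | step 7 | methyl (4Z,7R)-7-[(1R,2R)-2-formylcyclopropyl]-7-hydroxyhept-4-enoate | O=C[C@@H]1C[C@H]1[C@H](O)C/C=C\CCC(=O)OC
F5 | step 7 | (4Z,7R)-7-[(1R,2R)-2-formylcyclopropyl]-7-hydroxyhept-4-enoic acid | O=C[C@@H]1C[C@H]1[C@H](O)C/C=C\CCC(=O)O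
F6 | step 10 | (S,Z)-1-lithionon-3-en-1-yl N,N-diisopropylcarbamate ((−)-sparteine complex) | CCCCC/C=C\C[C@H]([Li])OC(=O)N(C(C)C)C(C)C
F7 | step 10 | 9-[(1E,3R,5Z)-1-(phenylsulfanyl)undeca-1,5-dien-3-yl]-9-borabicyclo[3.3.1]nonane | CCCCC/C=C\C[C@H](/C=C/Sc1ccccc1)B1C2CCCC1CCC2
F8 | step 10 | (5Z,8R)-8-{(1R,2R)-2-[(1S,2R,3Z,6Z)-1-hydroxy-2-(phenylsulfanyl)dodeca-3,6-dien-1-yl]cyclopropyl}-3,4,7,8-tetrahydro-2H-oxocin-2-one | CCCCC/C=C\C/C=C\[C@@H](Sc1ccccc1)[C@@H](O)[C@@H]1C[C@H]1[C@H]1C/C=C\CCC(=O)O1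
F9 | step 10 | sulfoxide of F8 (both sulfur epimers) | CCCCC/C=C\C/C=C\[C@@H](S(=O)c1ccccc1)[C@@H](O)[C@@H]1C[C@H]1[C@H]1C/C=C\CCC(=O)O1
F10 | step 10 | 14-O-phenylsulfenate of the target | CCCCC/C=C\C[C@H](OSc1ccccc1)/C=C/[C@@H](O)[C@@H]1C[C@H]1[C@H]1C/C=C\CCC(=O)O1
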